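The clock stops at 1.0 min, and this is what stands in the flask until then.

substrate 20 mM; reagent in the second phase 0.950 equiv; time 1.0 min; volume of the second phase over the first 0.25

    substrate + target → side product (k1 = 0.10 /M/s)
    substrate ⇌ dormant form (K2 = 1.3, k2 = 0.020 /s)
    substrate + reagent in the reaction phase ⇌ target (K3 = 35 /M, k3 = 110 /M/s)
    reagent in the reaction phase ⇌ reagent in the second phase, rate k4*([reagent in the reaction phase] - [reagent in the second phase]/K4) per volume of the first phase (K4 = 0.44, k4 = 1.1 /s)

1. target at 1.0 min, in percent of the substrate charged
2. part of the substrate charged that has reacted at 1.0 min

- in percentages every species weighs as the substrate in it: one side product counts as two
- in the second phase: reagent in the second phase; everything else is in the first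
- charges count per volume of the first phase; a concentration in a rate is the amount of a species over the volume of its own phase; every rate counts per litre of the first phase
- what has gone from substrate into another species counts as reacted, even if it can come back
- run time (flask): 1.0 min

*What is quick and what is slow?* Reagent in the reaction phase binds, by the forward rate alone at the charged concentrations, with a half-life of 0.32 s and transfers on a scale of 0.909 s, both far shorter than the 0.326 min in which substrate and dormant form relax. Target's half-life against the side-product step, 5.8 min, is longer than the run, so I drop that step.

*Which number carries the flask?* Set forward over back rate to one in each reversible step, and time drops out. Substrate outside target is then 2.30 times free substrate, and reagent outside target 1.11 times the reagent in the reaction phase. With x for target, C for the substrate charge and R for the reagent charge 19.0 mM, this gives xD = (C − x)(R − x), where D is the apparent dissociation constant, 72.9 mM.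

*And the yield?* Solving gives 3.50 mM of target, or 17.5% of the substrate charged.

*But is the dormant form balanced by then?* No. With the dormant form left out, D is 31.7 mM, which gives target 29.3%, the early level, and by my estimate a fraction 0.120 of the gap between the two balances remains at the end of the run. I commit to 18.9% target and 60.0% reacted.

The forecast gives 18.9% and 60%, holding that “the target stays in quasi-equilibrium with free substrate”.

The flask gives 18.9% target and 59.9% reacted. D puts the balance of the reversible steps at 17.5%, which is 1.4 percentage points below the target at 1.0 min; at 2.00 min target stands at 16.8%, lower than that balance.

In the flask charged with 50 mM of substrate, at the same equivalents, D stays 72.9 mM, and the rule gives 30.6% target. That flask's run gives 30.0%.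

(All constants were drawn at random within sensible limits; the result is computed.)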